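**Plan**

- Cuts, in retrosynthetic order: the angelate and acetate C–O bonds and the aldehyde oxidation level; the bond from the acrolein α-carbon to its exocyclic CH2; then, in one operation, the bond from the C3 oxygen to the future aldehyde carbon (as a lactone), the α-carbon–carbonyl-carbon bond (to CO) and the O1–C2 bond; last the C3–vinyl bond of an aryl vinyl carbinol.
- Enabling feature: on ring O1–C2–C3–C3a–C7a the C3 oxygen and the C2 carbon chain are cis, and the carbonyl carbon of that chain sits two bonds from C2, so O(C3)–C(=O)–Cα–C2–C3 can exist as a cis-fused five-membered lactone whose carbonyl arrives as CO while O1–C2 closes.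
- Forward: O-allyl 5-acetylsalicylaldehyde takes up vinyl, the phenol is freed, and the dihydrofuran ring and the lactone ring form together; the lactone is methylenated and reduced open, the two new hydroxyls are told apart, the side-chain ester goes on and the primary alcohol is oxidised last.
- Stereochemistry: C3 from ligand-controlled vinylzinc addition; C2 from C3, because the bicyclisation can only give the cis-fused lactone; the side-chain carbinol from catalyst-controlled transfer hydrogenation of the acetyl group; the Z alkene comes with angelic acid.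

Key step: step 4

Remark: 5-acetylsalicylaldehyde is taken as a purchasable compound, and the facial sense of the (+)-DAIB/divinylzinc addition is assumed to mirror that known for the (−)-ligand with dialkylzincs (Si-face delivery); it would be confirmed on compound 5 (Mosher esters) before going on.

**Route**

Step 1
Reactants: 1 5-acetylsalicylaldehyde
Product: 2 5-acetyl-2-(prop-2-en-1-yloxy)benzaldehyde
Conditions: allyl bromide, K2CO3, DMF, rt
Reagents that add atoms: allyl bromide, C=CCBr
Why: Williamson etherification of the acidic phenol should be clean, and the allyl ether masks the hydroxyl that would otherwise quench and chelate the zinc reagent while staying removable under neutral conditions.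

Step 2
Reactants: 2 5-acetyl-2-(prop-2-en-1-yloxy)benzaldehyde; 3 vinylmagnesium bromide
Product: 5 (R)-1-[3-(1-hydroxyprop-2-en-1-yl)-4-(prop-2-en-1-yloxy)phenyl]ethan-1-one, via divinylzinc 4 (not isolated)
Conditions: 3, ZnCl2 (0.5 equiv per 3), Et2O/THF, 0 °C to rt; 1,4-dioxane, filter, exchange to toluene; 2, (+)-DAIB [(2R)-3-exo-(dimethylamino)isoborneol] (5 mol%), toluene, −20 to 0 °C; H2O quench
Reagents that add atoms: vinylmagnesium bromide (3), C=C[Mg]Br; ZnCl2, Cl[Zn]Cl (zinc only in intermediate 4)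
Why: Amino-alcohol-catalysed enantioselective alkenylzinc addition to an aryl aldehyde: the salt-free zinc reagent leaves the aryl methyl ketone alone, and the (+)-ligand is expected to steer vinyl to the Re face of the aldehyde, setting the (R)-carbinol that becomes C3 of the target.

Step 3
Reactants: 5 (R)-1-[3-(1-hydroxyprop-2-en-1-yl)-4-(prop-2-en-1-yloxy)phenyl]ethan-1-one
Product: 6 (R)-1-[4-hydroxy-3-(1-hydroxyprop-2-en-1-yl)phenyl]ethan-1-one
Conditions: Pd(PPh3)4 (3 mol%), morpholine (5 equiv), THF, rt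
Reagents that add atoms: none
Why: Tsuji–Trost deallylation: zerovalent palladium ionises only the allyl aryl ether, whose phenoxide is a good leaving group, morpholine captures the allyl unit, and the unactivated secondary allylic alcohol with its stereocentre is left alone.

Step 4
Reactants: 6 (R)-1-[4-hydroxy-3-(1-hydroxyprop-2-en-1-yl)phenyl]ethan-1-one; 7 carbon monoxide
Product: 8 (3aS,8bS)-7-acetyl-3a,8b-dihydrofuro[3,2-b][1]benzofuran-2(3H)-one
Conditions: PdCl2 (10 mol%), CuCl2 (3 equiv), NaOAc (3 equiv), AcOH, CO (1 atm), rt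
Reagents that add atoms: carbon monoxide (7), [C-]#[O+]
Why: Divalent palladium binds the vinyl group next to the carbinol, the phenol oxygen adds to the internal alkene carbon (O1–C2) to leave a primary alkylpalladium, CO inserts to an acylpalladium and the C3 hydroxyl captures the acyl group, releasing zerovalent palladium that CuCl2 reoxidises. The closest known reaction type is the PdCl2/CuCl2 oxycarbonylative bicyclisation of pent-4-ene-1,3-diols to cis-fused 2,6-dioxabicyclo[3.3.0]octan-3-ones, together with the alkoxycarbonylative cyclisation of 2-allylphenols; here a phenol takes the place of the first hydroxyl. The dihydrofuran ring closes 5-exo-trig by O–C bond formation at the internal alkene carbon, and the lactone ring closes by 5-exo-trig attack of the C3 hydroxyl on the acylpalladium carbon. The one new stereocentre (C2 of the benzofuran, C3a of the tricycle) is controlled by the existing carbinol carbon: a five–five bicycle can only be cis-fused, oxypalladation is reversible and only the cis adduct can lactonise, so the (R)-carbinol should give the (3aS,8bS) lactone. The step needs 5-exo over 6-endo attack and CO insertion over β-hydride elimination, which the terminal alkene and the CO atmosphere secure, and it needs the benzylic allylic carbinol not to ionise, which the acetyl group para to the phenol oxygen and the acetate buffer secure.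

Step 5
Reactants: 8 (3aS,8bS)-7-acetyl-3a,8b-dihydrofuro[3,2-b][1]benzofuran-2(3H)-one
Product: 9 (3aS,8bS)-7-[(1R)-1-hydroxyethyl]-3a,8b-dihydrofuro[3,2-b][1]benzofuran-2(3H)-one
Conditions: RuCl[(R,R)-TsDPEN](p-cymene) (1 mol%), HCO2H/Et3N (5:2), CH2Cl2, rt
Reagents that add atoms: none
Why: Noyori asymmetric transfer hydrogenation of an aryl methyl ketone under catalyst control: the (R,R)-TsDPEN ruthenium hydride should give the (R)-1-arylethanol irrespective of the distant ring stereocentres, and the lactone does not react with the formate reductant.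

Step 6
Reactants: 9 (3aS,8bS)-7-[(1R)-1-hydroxyethyl]-3a,8b-dihydrofuro[3,2-b][1]benzofuran-2(3H)-one
Product: 10 (3aS,8bS)-7-[(1R)-1-(triethylsilyloxy)ethyl]-3a,8b-dihydrofuro[3,2-b][1]benzofuran-2(3H)-one
Conditions: TESCl, imidazole, DMF, 0 °C
Reagents that add atoms: chlorotriethylsilane, CC[Si](Cl)(CC)CC
Why: Silylation of the secondary benzylic alcohol is routine; the TES ether protects the carbinol from the amide base and the hydride to come and can later be removed with buffered HF without loss of a primary TBDPS ether.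

Step 7
Reactants: 10 (3aS,8bS)-7-[(1R)-1-(triethylsilyloxy)ethyl]-3a,8b-dihydrofuro[3,2-b][1]benzofuran-2(3H)-one
Product: 13 (3aS,8bS)-3-methylidene-7-[(1R)-1-(triethylsilyloxy)ethyl]-3a,8b-dihydrofuro[3,2-b][1]benzofuran-2(3H)-one, via Mannich base 11 (not isolated), via trimethylammonium iodide 12 (not isolated)
Conditions: LiN(i-Pr)2 (1.1 equiv), THF, −78 °C; CH2=NMe2+ I− (Eschenmoser's salt), −78 to 0 °C; MeI, MeOH, rt; aq NaHCO3, CH2Cl2, rt
Reagents that add atoms: Eschenmoser's salt (N,N-dimethylmethyleneiminium iodide), C=[N+](C)C.[I-]; iodomethane, CI (methyl only in intermediate 12)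
Why: Lactone α-methylenation by the Mannich route: the lithium enolate formed at −78 °C adds to the iminium salt, N-methylation turns the amine into a leaving group and bicarbonate induces E1cB loss of trimethylamine; low temperature and immediate trapping are meant to keep the enolate from expelling the C3a aryloxide.

Step 8
Reactants: 13 (3aS,8bS)-3-methylidene-7-[(1R)-1-(triethylsilyloxy)ethyl]-3a,8b-dihydrofuro[3,2-b][1]benzofuran-2(3H)-one
Product: 14 (2S,3S)-2-(3-hydroxyprop-1-en-2-yl)-5-[(1R)-1-(triethylsilyloxy)ethyl]-2,3-dihydro-1-benzofuran-3-ol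
Conditions: i-Bu2AlH (4 equiv), CH2Cl2, −78 to −20 °C; aq potassium sodium tartrate
Reagents that add atoms: none
Why: i-Bu2AlH reduces α-methylene-γ-lactones at the carbonyl (1,2) through the lactol aluminate to the 2-methylene-1,4-diol, which frees the C3 hydroxyl and the primary allylic alcohol without touching C2, C3 or the silyl ether.

Step 9
Reactants: 14 (2S,3S)-2-(3-hydroxyprop-1-en-2-yl)-5-[(1R)-1-(triethylsilyloxy)ethyl]-2,3-dihydro-1-benzofuran-3-ol
Product: 15 (2S,3S)-2-[3-(tert-butyldiphenylsilyloxy)prop-1-en-2-yl]-5-[(1R)-1-(triethylsilyloxy)ethyl]-2,3-dihydro-1-benzofuran-3-ol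
Conditions: TBDPSCl (1.1 equiv), imidazole, CH2Cl2, 0 °C
Reagents that add atoms: tert-butylchlorodiphenylsilane, CC(C)(C)[Si](Cl)(c1ccccc1)c1ccccc1
Why: The bulky silyl chloride should silylate the unhindered primary allylic hydroxyl much faster than the secondary benzylic C3 hydroxyl that sits cis to the C2 substituent.

Step 10
Reactants: 15 (2S,3S)-2-[3-(tert-butyldiphenylsilyloxy)prop-1-en-2-yl]-5-[(1R)-1-(triethylsilyloxy)ethyl]-2,3-dihydro-1-benzofuran-3-ol
Product: 16 (2S,3S)-2-[3-(tert-butyldiphenylsilyloxy)prop-1-en-2-yl]-5-[(1R)-1-(triethylsilyloxy)ethyl]-2,3-dihydro-1-benzofuran-3-yl acetate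
Conditions: Ac2O, pyridine, DMAP (cat.), CH2Cl2, 0 °C to rt
Reagents that add atoms: acetic anhydride, CC(=O)OC(C)=O
Why: DMAP-catalysed acetylation of the secondary alcohol takes place at oxygen with retention at C3, and the basic medium avoids ionising the benzylic C3–O bond.

Step 11
Reactants: 16 (2S,3S)-2-[3-(tert-butyldiphenylsilyloxy)prop-1-en-2-yl]-5-[(1R)-1-(triethylsilyloxy)ethyl]-2,3-dihydro-1-benzofuran-3-yl acetate
Product: 17 (2S,3S)-2-[3-(tert-butyldiphenylsilyloxy)prop-1-en-2-yl]-5-[(1R)-1-hydroxyethyl]-2,3-dihydro-1-benzofuran-3-yl acetate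
Conditions: HF·pyridine, pyridine, THF, 0 °C
Reagents that add atoms: none
Why: Pyridine-buffered HF cleaves a secondary TES ether far faster than a primary TBDPS ether, leaves the acetate alone and is not acidic enough to ionise the para-alkoxybenzylic carbinol.

Step 12
Reactants: 17 (2S,3S)-2-[3-(tert-butyldiphenylsilyloxy)prop-1-en-2-yl]-5-[(1R)-1-hydroxyethyl]-2,3-dihydro-1-benzofuran-3-yl acetate; 18 angelic acid
Product: 20 (1R)-1-{(2S,3S)-3-acetoxy-2-[3-(tert-butyldiphenylsilyloxy)prop-1-en-2-yl]-2,3-dihydro-1-benzofuran-5-yl}ethyl (2Z)-2-methylbut-2-enoate, via Yamaguchi mixed anhydride 19 (not isolated)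
Conditions: 18, 2,4,6-Cl3C6H2COCl, Et3N, toluene, rt; then 17, 70 °C
Reagents that add atoms: angelic acid (18), C/C=C(/C)C(=O)O; 2,4,6-trichlorobenzoyl chloride, O=C(Cl)c1c(Cl)cc(Cl)cc1Cl (aroyl group only in intermediate 19)
Why: Yamaguchi esterification through the mixed anhydride, run without DMAP, is the standard way to transfer the angeloyl group without Z to E isomerisation to the tiglate; the alcohol attacks the less hindered angeloyl carbonyl and the carbinol keeps its (R) configuration because only the O–H bond is broken.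

Step 13
Reactants: 20 (1R)-1-{(2S,3S)-3-acetoxy-2-[3-(tert-butyldiphenylsilyloxy)prop-1-en-2-yl]-2,3-dihydro-1-benzofuran-5-yl}ethyl (2Z)-2-methylbut-2-enoate
Product: 21 (1R)-1-[(2S,3S)-3-acetoxy-2-(3-hydroxyprop-1-en-2-yl)-2,3-dihydro-1-benzofuran-5-yl]ethyl (2Z)-2-methylbut-2-enoate
Conditions: Bu4NF, AcOH (1:1), THF, 0 °C to rt
Reagents that add atoms: none
Why: Fluoride cleaves the primary TBDPS ether, and the acetic acid buffer keeps the medium from becoming basic enough for acetyl migration from the C3 oxygen to the new primary hydroxyl or for angelate isomerisation.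

Step 14
Reactants: 21 (1R)-1-[(2S,3S)-3-acetoxy-2-(3-hydroxyprop-1-en-2-yl)-2,3-dihydro-1-benzofuran-5-yl]ethyl (2Z)-2-methylbut-2-enoate
Product: 22 (1R)-1-[(2S,3S)-3-acetoxy-2-(3-oxoprop-1-en-2-yl)-2,3-dihydro-1-benzofuran-5-yl]ethyl (2Z)-2-methylbut-2-enoate
Conditions: activated MnO2 (excess), CH2Cl2, rt
Reagents that add atoms: none
Why: Activated MnO2 oxidises the primary allylic alcohol to the 2-substituted acrolein under neutral heterogeneous conditions that stop at the aldehyde and spare the two esters and the acid-labile benzylic C–O bonds.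

**Compound list**

1 | 5-acetylsalicylaldehyde (5-acetyl-2-hydroxybenzaldehyde) | CC(=O)c1ccc(O)c(C=O)c1 | starting material
2 | 5-acetyl-2-(prop-2-en-1-yloxy)benzaldehyde | CC(=O)c1ccc(OCC=C)c(C=O)c1 | intermediate
3 | vinylmagnesium bromide | C=C[Mg]Br | starting material
4 | divinylzinc (formed in the flask) | C=C[Zn]C=C | intermediate
5 | (R)-1-[3-(1-hydroxyprop-2-en-1-yl)-4-(prop-2-en-1-yloxy)phenyl]ethan-1-one | CC(=O)c1ccc(OCC=C)c(c1)[C@H](O)C=C | intermediate
6 | (R)-1-[4-hydroxy-3-(1-hydroxyprop-2-en-1-yl)phenyl]ethan-1-one | CC(=O)c1ccc(O)c(c1)[C@H](O)C=C | intermediate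
7 | carbon monoxide | [C-]#[O+] | starting material
8 | (3aS,8bS)-7-acetyl-3a,8b-dihydrofuro[3,2-b][1]benzofuran-2(3H)-one (cis-fused lactone) | O=C1C[C@@H]2Oc3ccc(C(C)=O)cc3[C@@H]2O1 | intermediate
9 | (3aS,8bS)-7-[(1R)-1-hydroxyethyl]-3a,8b-dihydrofuro[3,2-b][1]benzofuran-2(3H)-one | O=C1C[C@@H]2Oc3ccc([C@@H](C)O)cc3[C@@H]2O1 | intermediate
10 | (3aS,8bS)-7-[(1R)-1-(triethylsilyloxy)ethyl]-3a,8b-dihydrofuro[3,2-b][1]benzofuran-2(3H)-one | O=C1C[C@@H]2Oc3ccc([C@@H](C)O[Si](CC)(CC)CC)cc3[C@@H]2O1 | intermediate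
11 | Mannich base: (3aS,8bS)-3-[(dimethylamino)methyl]-7-[(1R)-1-(triethylsilyloxy)ethyl]-3a,8b-dihydrofuro[3,2-b][1]benzofuran-2(3H)-one, C3 epimers (formed in the flask) | O=C1C(CN(C)C)[C@@H]2Oc3ccc([C@@H](C)O[Si](CC)(CC)CC)cc3[C@@H]2O1 | intermediate
12 | trimethylammonium iodide of 11: {(3aS,8bS)-2-oxo-7-[(1R)-1-(triethylsilyloxy)ethyl]-2,3,3a,8b-tetrahydrofuro[3,2-b][1]benzofuran-3-yl}-N,N,N-trimethylmethanaminium iodide (formed in the flask) | O=C1C(C[N+](C)(C)C)[C@@H]2Oc3ccc([C@@H](C)O[Si](CC)(CC)CC)cc3[C@@H]2O1.[I-] | intermediate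
13 | (3aS,8bS)-3-methylidene-7-[(1R)-1-(triethylsilyloxy)ethyl]-3a,8b-dihydrofuro[3,2-b][1]benzofuran-2(3H)-one | O=C1C(=C)[C@@H]2Oc3ccc([C@@H](C)O[Si](CC)(CC)CC)cc3[C@@H]2O1 | intermediate
14 | (2S,3S)-2-(3-hydroxyprop-1-en-2-yl)-5-[(1R)-1-(triethylsilyloxy)ethyl]-2,3-dihydro-1-benzofuran-3-ol | C=C(CO)[C@@H]1Oc2ccc([C@@H](C)O[Si](CC)(CC)CC)cc2[C@@H]1O | intermediate
15 | (2S,3S)-2-[3-(tert-butyldiphenylsilyloxy)prop-1-en-2-yl]-5-[(1R)-1-(triethylsilyloxy)ethyl]-2,3-dihydro-1-benzofuran-3-ol | C=C(CO[Si](c3ccccc3)(c3ccccc3)C(C)(C)C)[C@@H]1Oc2ccc([C@@H](C)O[Si](CC)(CC)CC)cc2[C@@H]1O | intermediate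
16 | (2S,3S)-2-[3-(tert-butyldiphenylsilyloxy)prop-1-en-2-yl]-5-[(1R)-1-(triethylsilyloxy)ethyl]-2,3-dihydro-1-benzofuran-3-yl acetate | C=C(CO[Si](c3ccccc3)(c3ccccc3)C(C)(C)C)[C@@H]1Oc2ccc([C@@H](C)O[Si](CC)(CC)CC)cc2[C@@H]1OC(C)=O | intermediate
17 | (2S,3S)-2-[3-(tert-butyldiphenylsilyloxy)prop-1-en-2-yl]-5-[(1R)-1-hydroxyethyl]-2,3-dihydro-1-benzofuran-3-yl acetate | C=C(CO[Si](c3ccccc3)(c3ccccc3)C(C)(C)C)[C@@H]1Oc2ccc([C@@H](C)O)cc2[C@@H]1OC(C)=O | intermediate
18 | angelic acid [(2Z)-2-methylbut-2-enoic acid] | C/C=C(/C)C(=O)O | starting material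
19 | Yamaguchi mixed anhydride: (2Z)-2-methylbut-2-enoic 2,4,6-trichlorobenzoic anhydride (formed in the flask) | C/C=C(/C)C(=O)OC(=O)c1c(Cl)cc(Cl)cc1Cl | intermediate
20 | (1R)-1-{(2S,3S)-3-acetoxy-2-[3-(tert-butyldiphenylsilyloxy)prop-1-en-2-yl]-2,3-dihydro-1-benzofuran-5-yl}ethyl (2Z)-2-methylbut-2-enoate | C=C(CO[Si](c3ccccc3)(c3ccccc3)C(C)(C)C)[C@@H]1Oc2ccc([C@@H](C)OC(=O)/C(C)=C\C)cc2[C@@H]1OC(C)=O | intermediate
21 | (1R)-1-[(2S,3S)-3-acetoxy-2-(3-hydroxyprop-1-en-2-yl)-2,3-dihydro-1-benzofuran-5-yl]ethyl (2Z)-2-methylbut-2-enoate | C=C(CO)[C@@H]1Oc2ccc([C@@H](C)OC(=O)/C(C)=C\C)cc2[C@@H]1OC(C)=O | intermediate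
22 | (1R)-1-[(2S,3S)-3-acetoxy-2-(3-oxoprop-1-en-2-yl)-2,3-dihydro-1-benzofuran-5-yl]ethyl (2Z)-2-methylbut-2-enoate (CNP0294391.4) | C=C(C=O)[C@@H]1Oc2ccc([C@@H](C)OC(=O)/C(C)=C\C)cc2[C@@H]1OC(C)=O | target

**Step count and risks**

Total step count: 14. Longest linear sequence: 14 steps, from 1 to 22; compounds 3, 7 and 18 are bought.

Steps most likely to fail, riskiest first:

Step 7. The lithium enolate may expel the C3a aryloxide (retro-oxa-Michael opening of the dihydrofuran ring) faster than the iminium salt captures it, and the opened butenolide would put the C8b stereocentre at risk through its acidic γ-position. The fallback leaves the lactone oxidation level before the methylene carbon is introduced, so that no metal enolate and no strong base are involved. From 10, one equivalent of i-Bu2AlH in CH2Cl2 at −78 °C should give the lactol (3aS,8bS)-7-[(1R)-1-(triethylsilyloxy)ethyl]-2,3,3a,8b-tetrahydrofuro[3,2-b][1]benzofuran-2-ol F1. Its open hydroxy-aldehyde form would be methylenated under amine catalysis (aqueous formaldehyde, pyrrolidine, propionic acid, i-PrOH, 45 °C; Mannich condensation through the enamine) to the α-methylene lactol (3aS,8bS)-3-methylidene-7-[(1R)-1-(triethylsilyloxy)ethyl]-2,3,3a,8b-tetrahydrofuro[3,2-b][1]benzofuran-2-ol F2. Luche reduction (NaBH4, CeCl3·7H2O, MeOH, 0 °C) of the open enal form should then give diol 14, where the route resumes.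

Step 4. The benzylic allylic hydroxyl may ionise in acetic acid (ortho-quinone methide formation, acetolysis, racemisation), or β-hydride elimination from the alkylpalladium may outrun CO insertion; either drains material from the bicyclisation. The fallback makes the same O1–C2 and lactone C–O bonds by conjugate addition instead of oxypalladation and brings the carbonyl carbon in as an acrylate. From 6, cross-metathesis with methyl acrylate (second-generation Hoveyda–Grubbs catalyst, CH2Cl2, 40 °C) should give methyl (2E,4R)-4-(5-acetyl-2-hydroxyphenyl)-4-hydroxybut-2-enoate F3. A catalytic base (K2CO3 in MeCN) would trigger 5-exo-trig oxa-Michael addition of the phenoxide to give methyl [(2S,3S)-5-acetyl-3-hydroxy-2,3-dihydro-1-benzofuran-2-yl]acetate F4, which is not isolated. The oxa-Michael step is reversible and only the cis isomer can lactonise, so the mixture should drain to lactone 8, where the route resumes.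

Step 2. Facial selectivity may be poor because residual magnesium halide or the ortho ether oxygen opens an unselective background addition, or vinyl transfer from a poorly defined zinc reagent may be sluggish. The fallback separates C–C bond formation from the asymmetric event. From 2, vinylmagnesium bromide (1.05 equiv, THF, −78 °C, aldehyde-selective) should give racemic 1-[3-(1-hydroxyprop-2-en-1-yl)-4-(prop-2-en-1-yloxy)phenyl]ethan-1-one F5. Sharpless kinetic resolution (Ti(Oi-Pr)4, diisopropyl D-tartrate, t-BuOOH 0.6 equiv, 4 Å sieves, CH2Cl2, −20 °C) should epoxidise the (S)-enantiomer to the erythro epoxy alcohol 1-{3-[(R)-hydroxy[(2S)-oxiran-2-yl]methyl]-4-(prop-2-en-1-yloxy)phenyl}ethan-1-one F6, removed by chromatography. The (R)-alcohol 5 is left, where the route resumes; the allyl ether is not an allylic alcohol and should not be epoxidised.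

**Further compounds**

F1 | step 7 | (3aS,8bS)-7-[(1R)-1-(triethylsilyloxy)ethyl]-2,3,3a,8b-tetrahydrofuro[3,2-b][1]benzofuran-2-ol (anomers) | OC1C[C@@H]2Oc3ccc([C@@H](C)O[Si](CC)(CC)CC)cc3[C@@H]2O1
F2 | step 7 | (3aS,8bS)-3-methylidene-7-[(1R)-1-(triethylsilyloxy)ethyl]-2,3,3a,8b-tetrahydrofuro[3,2-b][1]benzofuran-2-ol (anomers) | OC1C(=C)[C@@H]2Oc3ccc([C@@H](C)O[Si](CC)(CC)CC)cc3[C@@H]2O1
F3 | step 4 | methyl (2E,4R)-4-(5-acetyl-2-hydroxyphenyl)-4-hydroxybut-2-enoate | COC(=O)/C=C/[C@@H](O)c1cc(C(C)=O)ccc1O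
F4 | step 4 | methyl [(2S,3S)-5-acetyl-3-hydroxy-2,3-dihydro-1-benzofuran-2-yl]acetate | COC(=O)C[C@@H]1Oc2ccc(C(C)=O)cc2[C@@H]1O
F5 | step 2 | racemic 1-[3-(1-hydroxyprop-2-en-1-yl)-4-(prop-2-en-1-yloxy)phenyl]ethan-1-one | CC(=O)c1ccc(OCC=C)c(c1)C(O)C=C
F6 | step 2 | 1-{3-[(R)-hydroxy[(2S)-oxiran-2-yl]methyl]-4-(prop-2-en-1-yloxy)phenyl}ethan-1-one | CC(=O)c1ccc(OCC=C)c(c1)[C@@H](O)[C@@H]2CO2
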